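Retrosynthesis: the diaryl ether is cut at the ring A C5–O bond (phenoxide addition–elimination on a 3-chlorocyclohexenone), ring A is then opened at C1–C6 and C4–C5 (enone plus dimethyl malonate), and both quaternary carbons are traced back to farnesyl diethyl phosphate.
Enabling feature: ring A carries oxygen on C3, C4 and C5 and the quaternary side-chain carbon on C1; this maps onto a 2-alkoxy-5-alkylcyclohexane-1,3-dione whose C3 and C5 carbonyls are constitutionally equivalent, so either may take up the ring B oxygen.
Forward, ring A series: farnesol → allylic phosphate → silyl enyne (copper-catalysed SN2′) → terminal alkyne → E-iodoalkene → alkoxymethyl enone; ring A is closed as a cyclohexanedione ester, decarboxylated and converted into the β-chloro enone.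
Ring B is present from the start as catechol: silyl/acetal differentiation, ortho-metalation and SN2′ arylation of the same phosphate, then desilylation to a monophenol.
The halves are joined through oxygen, ring A is then dehydrogenated to the arene and the two acetals are removed.
Stereochemistry: both quaternary centres come from catalyst-controlled SN2′ substitutions run with antipodal ligands (R beside ring A, S beside ring B); the E-alkenes come from (E,E)-farnesol; ring centres created in the annulation are erased on aromatisation.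

Key step: step 8

Remark (assumption): both antipodes of the chiral imidazolinium sulfonate (NHC precursor) are taken as available, and the antipode that serves each series is assigned in a calibration run, since the sense of induction is not presumed here.
Numbering and abbreviations: ring A is numbered C1 (side chain), C3 and C4 (hydroxyls), C5 (aryloxy). "R-chain" = (3R,6E)-3,7,11-trimethyldodeca-1,6,10-trien-3-yl and "S-chain" = (3S,6E)-3,7,11-trimethyldodeca-1,6,10-trien-3-yl, that is, a quaternary carbon bearing methyl, vinyl and (E)-4,8-dimethylnona-3,7-dienyl.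

Step 1
Reactants: 1 (2E,6E)-farnesol
Product: 2 (2E,6E)-3,7,11-trimethyldodeca-2,6,10-trien-1-yl diethyl phosphate
Conditions: ClP(O)(OEt)2, Et3N, DMAP (cat.), CH2Cl2, 0 → 22 °C
Reagents that add atoms: diethyl chlorophosphate, CCOP(=O)(Cl)OCC
Why: Standard O-phosphorylation of a primary allylic alcohol with a chlorophosphate under amine base and nucleophilic catalysis, which installs the leaving group for copper-catalysed allylic substitution and leaves the three alkenes untouched.

Step 2
Reactants: 2 farnesyl diethyl phosphate; 3 trimethylsilylacetylene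
Product: 5 trimethyl[(3R,6E)-3-ethenyl-3,7,11-trimethyldodeca-6,10-dien-1-yn-1-yl]silane, via diisobutyl(silylethynyl)alane 4 (not isolated)
Conditions: 3, i-Bu2AlH, Et3N (5 mol%), hexanes, 22 °C; then 2, CuCl2·2H2O (2 mol%), chiral 4,5-diphenylimidazolinium N-(2-sulfonatoaryl) zwitterion (NHC precursor, 2 mol%, antipode giving R), THF, −15 °C; aqueous potassium sodium tartrate work-up
Reagents that add atoms: none
Why: Copper-catalysed enantioselective SN2′ allylic substitution of a γ,γ-disubstituted allylic phosphate with a dialkyl(alkynyl)aluminium (made by amine-promoted deprotonative alumination of the alkyne) is an established route to alkynyl-bearing quaternary carbons, and the catalyst generated from CuCl2·2H2O and the chiral imidazolinium sulfonate differentiates the two faces of C3 of the E-alkene so that the chosen ligand antipode fixes the R configuration.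

Step 3
Reactants: 5 silyl enyne
Product: 6 (3R,6E)-3-ethenyl-3,7,11-trimethyldodeca-6,10-dien-1-yne
Conditions: K2CO3 (cat.), MeOH, 22 °C
Reagents that add atoms: none
Why: Carbonate-catalysed methanolysis of the alkynyl C–Si bond (protodesilylation) is selective for the silylalkyne and cannot affect the quaternary centre.

Step 4
Reactants: 6 terminal alkyne
Product: 8 (1E,3R,6E)-3-ethenyl-1-iodo-3,7,11-trimethyldodeca-1,6,10-triene, via alkenylzirconocene chloride 7 (not isolated)
Conditions: Cp2Zr(H)Cl (1.1 equiv), THF, 22 °C, dark; then I2 (1.05 equiv), THF, −78 → 0 °C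
Reagents that add atoms: iodine, II
Why: Hydrozirconation delivers Zr–H syn and with terminal regiochemistry to the alkyne far faster than to the vinyl group on the quaternary carbon or to the trisubstituted alkenes, and iodinolysis of the C–Zr bond with retention gives the E-iodoalkene (hydrozirconation–iodination).

Step 5
Reactants: 9 methyl glycolate
Product: 10 methyl 2-(methoxymethoxy)acetate
Conditions: MOMCl, i-Pr2NEt, CH2Cl2, 0 → 22 °C
Reagents that add atoms: chloromethyl methyl ether, COCCl
Why: Williamson-type alkylation of the hydroxyl with chloromethyl methyl ether under amine base is the routine way to a methoxymethyl ether, and the ester is inert to it.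

Step 6
Reactants: 10 methyl 2-(methoxymethoxy)acetate
Product: 11 N-methoxy-2-(methoxymethoxy)-N-methylacetamide
Conditions: MeNH(OMe)·HCl, i-PrMgCl, THF, −20 °C
Reagents that add atoms: N,O-dimethylhydroxylamine hydrochloride, CNOC.Cl
Why: Acyl substitution of the methyl ester by the chloromagnesium amide of N,O-dimethylhydroxylamine is the standard one-step preparation of an N-methoxy-N-methylamide.

Step 7
Reactants: 8 E-iodoalkene; 11 N-methoxy-N-methylamide
Product: 14 (3E,5R,8E)-5-ethenyl-1-(methoxymethoxy)-5,9,13-trimethyltetradeca-3,8,12-trien-2-one, via alkenyllithium 12 (not isolated), via lithium hemiaminal adduct 13 (not isolated)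
Conditions: t-BuLi (2 equiv), Et2O, −78 °C; then 11, −78 → −20 °C; aq. NH4Cl
Reagents that add atoms: none
Why: Iodine–lithium exchange proceeds with retention of the E geometry and the alkenyllithium adds only once to the N-methoxy-N-methylamide because the chelated adduct 13 persists until work-up (Weinreb ketone synthesis), the quaternary centre being a spectator.

Step 8
Reactants: 14 (R)-enone; 15 dimethyl malonate
Product: 17 methyl 2-hydroxy-3-(methoxymethoxy)-4-oxo-6-(R-chain)cyclohex-2-ene-1-carboxylate (enol form; ring centres C1 and C6 unassigned), via Michael adduct 16 (not isolated)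
Conditions: NaOMe (1.5 equiv), MeOH, 22 → 65 °C; then 1 M HCl to pH 4, 0 °C
Reagents that add atoms: none
Why: Sodium dimethyl malonate adds reversibly to the β-carbon of 14 to give 16, and the enolate formed on the methoxymethoxy-bearing carbon of 16 then attacks one ester carbonyl and expels methoxide; this is a Michael–Claisen (Dieckmann-type) annulation, the reaction that converts mesityl oxide and a malonate into dimedone. The one ring formed, the carbocycle that becomes ring A, closes in a 6-(enolendo)-exo-trig mode, so that the Michael step makes the C1–C6 bond and the acylation the C4–C5 bond, and the sequence is pulled to completion by deprotonation of the β-dicarbonyl product. Two ring stereocentres arise (the carbons bearing the side chain and the ester); neither is controlled, because the ester-bearing one is epimerisable and is lost in step 9 and the other is erased on aromatisation, while the quaternary centre carries no acidic hydrogen and is not at risk. The step needs 1,4- rather than 1,2-attack at a β-carbon that sits next to the quaternary centre, which is expected because the stabilised malonate anion adds reversibly (any 1,2-adduct reverts) and the conjugate adduct is drained by ring closure, and it needs C-acylation from the alkoxy side of the ketone, which ring size enforces since the other enolate could only close a four-membered ring.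

Step 9
Reactants: 17 cyclohexanedione ester
Product: 19 3-hydroxy-2-(methoxymethoxy)-5-(R-chain)cyclohex-2-en-1-one (enol form of the 1,3-dione), via β-keto acid 18 (not isolated)
Conditions: 2 M aq. NaOH, MeOH, 65 °C; then 1 M HCl to pH 3, 0 °C; then 45 °C
Reagents that add atoms: none
Why: Saponification of the enolised β-keto ester and mild acidification give a vinylogous β-keto acid that loses carbon dioxide on gentle warming (ester hydrolysis–decarboxylation), at an acidity and temperature the methoxymethyl acetal should tolerate, and the ester-bearing stereocentre disappears.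

Step 10
Reactants: 19 enolic 1,3-dione
Product: 20 3-chloro-2-(methoxymethoxy)-5-(R-chain)cyclohex-2-en-1-one (both C5 epimers)
Conditions: Ph3P, CCl4, MeCN, 22 → 40 °C
Reagents that add atoms: carbon tetrachloride, ClC(Cl)(Cl)Cl
Why: The enolic 1,3-dione is O-phosphonylated by the Ph3P–CCl4 couple and chloride then displaces triphenylphosphine oxide by addition–elimination (Appel-type conversion of a 1,3-dione into a β-chloro enone) under neutral conditions that spare the acetal, and since the two carbonyls differ only as diastereotopic groups a single constitution results.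

Step 11
Reactants: 21 catechol
Product: 22 2-{[tri(propan-2-yl)silyl]oxy}phenol
Conditions: TIPSCl (1 equiv), imidazole, DMF, 0 → 22 °C (catechol 2 equiv)
Reagents that add atoms: chlorotri(propan-2-yl)silane, CC(C)[Si](Cl)(C(C)C)C(C)C
Why: Silylation of one hydroxyl of catechol used in excess with the bulky chlorosilane is a standard mono-protection, the second silylation being slowed by the neighbouring triisopropylsilyloxy group.

Step 12
Reactants: 22 mono-silyl catechol
Product: 23 [2-(methoxymethoxy)phenoxy]tri(propan-2-yl)silane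
Conditions: MOMCl, i-Pr2NEt, CH2Cl2, 0 → 22 °C
Reagents that add atoms: chloromethyl methyl ether, COCCl
Why: Alkylation of the remaining phenol with chloromethyl methyl ether under amine base (methoxymethyl ether formation) installs the group that both protects the future ring B hydroxyl and directs the metalation of step 13.

Step 13
Reactants: 23 differentiated catechol; 2 farnesyl diethyl phosphate
Product: 26 [2-(methoxymethoxy)-3-(S-chain)phenoxy]tri(propan-2-yl)silane, via aryllithium 24 (not isolated), via aryl(diethyl)alane 25 (not isolated)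
Conditions: n-BuLi, Et2O, 0 → 22 °C; Et2AlCl, −78 → 22 °C; then 2, CuCl2·2H2O (5 mol%), chiral 4,5-diphenylimidazolinium N-(2-sulfonatoaryl) zwitterion (NHC precursor, 5 mol%, antipode giving S), THF, −30 → −15 °C; aqueous potassium sodium tartrate work-up
Reagents that add atoms: none
Why: The methoxymethoxy group directs lithiation to its only free ortho position (directed ortho-metalation), transmetalation gives an aryl(diethyl)aluminium whose aryl group is transferred in a copper-catalysed enantioselective SN2′ allylic substitution of the trisubstituted phosphate, and the catalyst generated from CuCl2·2H2O and the antipodal imidazolinium sulfonate selects the opposite face of C3 so that the S quaternary centre results.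

Step 14
Reactants: 26 silyl ether
Product: 27 2-(methoxymethoxy)-3-(S-chain)phenol
Conditions: Bu4NF, THF, 0 °C; aq. NH4Cl
Reagents that add atoms: none
Why: Fluoride cleaves the aryl silyl ether (desilylation) without touching the methoxymethyl ether, so that only the oxygen remote from the quaternary carbon is set free.

Step 15
Reactants: 20 β-chloro enone; 27 ring B phenol
Product: 28 2-(methoxymethoxy)-3-[2-(methoxymethoxy)-3-(S-chain)phenoxy]-5-(R-chain)cyclohex-2-en-1-one (both C5 epimers)
Conditions: Cs2CO3, DMF, 50 °C
Reagents that add atoms: none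
Why: The caesium phenoxide adds to the chlorine-bearing β-carbon of the vinylogous acid chloride and the resulting enolate expels chloride (addition–elimination, nucleophilic vinylic substitution), which forms the hindered ring A C5–O bond without any aryl–oxygen cross-coupling.

Step 16
Reactants: 28 aryloxy enone
Product: 30 2-(methoxymethoxy)-3-[2-(methoxymethoxy)-3-(S-chain)phenoxy]-6-(phenylselanyl)-5-(R-chain)cyclohex-2-en-1-one (ring diastereomers), via lithium dienolate 29 (not isolated)
Conditions: LiN(i-Pr)2, THF, −78 °C; then PhSeCl, −78 °C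
Reagents that add atoms: benzeneselenenyl chloride, Cl[Se]c1ccccc1
Why: Kinetic deprotonation of the vinylogous ester at the α′-methylene and trapping of the enolate with PhSeCl is a standard α-selenenylation, and a minor γ-selenide would converge on the same arene in step 17.

Step 17
Reactants: 30 α′-selenide
Product: 33 2-(methoxymethoxy)-3-[2-(methoxymethoxy)-3-(S-chain)phenoxy]-5-(R-chain)phenol, via selenoxide 31 (not isolated), via cyclohexadienone 32 (not isolated)
Conditions: mCPBA (1.05 equiv), CH2Cl2, −78 °C; then i-Pr2NH, −78 → 22 °C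
Reagents that add atoms: none
Why: Oxidation at selenium at low temperature and syn-elimination of the selenoxide give the cross-conjugated dienone 32, which tautomerises at once to the phenol (selenoxide elimination with aromatisation), the amine intercepting the selenenic acid before it can add to the alkenes, and the ring stereocentres vanish.

Step 18
Reactants: 33 bis(methoxymethyl) ether
Product: 35 3-{2-hydroxy-3-[(3S,6E)-3,7,11-trimethyldodeca-1,6,10-trien-3-yl]phenoxy}-5-[(3R,6E)-3,7,11-trimethyldodeca-1,6,10-trien-3-yl]benzene-1,2-diol (CNP0325484.1), via tris(trimethylsilyl) ether 34 (not isolated)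
Conditions: TMSOTf, 2,2′-bipyridyl, MeCN–CH2Cl2, 0 → 22 °C; then H2O, 22 °C; under argon
Reagents that add atoms: none
Why: The silyl triflate–bipyridyl couple exchanges the aryl methoxymethyl ethers for trimethylsilyl ethers without free protic acid and water then releases the three phenols (methoxymethyl ether cleavage), so that the trisubstituted alkenes and the air-sensitive catechol never meet strong acid.

Compound list
1 | (2E,6E)-farnesol | CC(C)=CCC/C(C)=C/CC/C(C)=C/CO | starting material
2 | (2E,6E)-3,7,11-trimethyldodeca-2,6,10-trien-1-yl diethyl phosphate | CC(C)=CCC/C(C)=C/CC/C(C)=C/COP(=O)(OCC)OCC | intermediate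
3 | trimethylsilylacetylene | C#C[Si](C)(C)C | starting material
4 | diisobutyl[(trimethylsilyl)ethynyl]aluminium | CC(C)C[Al](CC(C)C)C#C[Si](C)(C)C | intermediate
5 | trimethyl[(3R,6E)-3-ethenyl-3,7,11-trimethyldodeca-6,10-dien-1-yn-1-yl]silane | C=C[C@@](C)(CC/C=C(\C)CCC=C(C)C)C#C[Si](C)(C)C | intermediate
6 | (3R,6E)-3-ethenyl-3,7,11-trimethyldodeca-6,10-dien-1-yne | C=C[C@@](C)(CC/C=C(\C)CCC=C(C)C)C#C | intermediate
7 | chlorobis(cyclopentadienyl)[(1E,3R,6E)-3-ethenyl-3,7,11-trimethyldodeca-1,6,10-trien-1-yl]zirconium | C=C[C@@](C)(CC/C=C(\C)CCC=C(C)C)/C=C/[Zr](Cl)(C1C=CC=C1)C1C=CC=C1 | intermediate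
8 | (1E,3R,6E)-3-ethenyl-1-iodo-3,7,11-trimethyldodeca-1,6,10-triene | C=C[C@@](C)(CC/C=C(\C)CCC=C(C)C)/C=C/I | intermediate
9 | methyl glycolate | COC(=O)CO | starting material
10 | methyl 2-(methoxymethoxy)acetate | COCOCC(=O)OC | intermediate
11 | N-methoxy-2-(methoxymethoxy)-N-methylacetamide | COCOCC(=O)N(C)OC | intermediate
12 | [(1E,3R,6E)-3-ethenyl-3,7,11-trimethyldodeca-1,6,10-trien-1-yl]lithium | C=C[C@@](C)(CC/C=C(\C)CCC=C(C)C)/C=C/[Li] | intermediate
13 | lithium (3E,5R,8E)-5-ethenyl-2-[methoxy(methyl)amino]-1-(methoxymethoxy)-5,9,13-trimethyltetradeca-3,8,12-trien-2-olate | C=C[C@@](C)(CC/C=C(\C)CCC=C(C)C)/C=C/C(O[Li])(COCOC)N(C)OC | intermediate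
14 | (3E,5R,8E)-5-ethenyl-1-(methoxymethoxy)-5,9,13-trimethyltetradeca-3,8,12-trien-2-one | C=C[C@@](C)(CC/C=C(\C)CCC=C(C)C)/C=C/C(=O)COCOC | intermediate
15 | dimethyl malonate | COC(=O)CC(=O)OC | starting material
16 | dimethyl 2-[(5R,8E)-5-ethenyl-1-(methoxymethoxy)-5,9,13-trimethyl-2-oxotetradeca-8,12-dien-4-yl]propanedioate (C4 epimers) | C=C[C@@](C)(CC/C=C(\C)CCC=C(C)C)C(CC(=O)COCOC)C(C(=O)OC)C(=O)OC | intermediate
17 | methyl 2-hydroxy-3-(methoxymethoxy)-4-oxo-6-(R-chain)cyclohex-2-ene-1-carboxylate | C=C[C@@](C)(CC/C=C(\C)CCC=C(C)C)C1CC(=O)C(OCOC)=C(O)C1C(=O)OC | intermediate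
18 | 2-hydroxy-3-(methoxymethoxy)-4-oxo-6-(R-chain)cyclohex-2-ene-1-carboxylic acid | C=C[C@@](C)(CC/C=C(\C)CCC=C(C)C)C1CC(=O)C(OCOC)=C(O)C1C(=O)O | intermediate
19 | 3-hydroxy-2-(methoxymethoxy)-5-(R-chain)cyclohex-2-en-1-one | C=C[C@@](C)(CC/C=C(\C)CCC=C(C)C)C1CC(=O)C(OCOC)=C(O)C1 | intermediate
20 | 3-chloro-2-(methoxymethoxy)-5-(R-chain)cyclohex-2-en-1-one | C=C[C@@](C)(CC/C=C(\C)CCC=C(C)C)C1CC(=O)C(OCOC)=C(Cl)C1 | intermediate
21 | catechol | Oc1ccccc1O | starting material
22 | 2-{[tri(propan-2-yl)silyl]oxy}phenol | CC(C)[Si](Oc1ccccc1O)(C(C)C)C(C)C | intermediate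
23 | [2-(methoxymethoxy)phenoxy]tri(propan-2-yl)silane | COCOc1ccccc1O[Si](C(C)C)(C(C)C)C(C)C | intermediate
24 | [2-(methoxymethoxy)-3-{[tri(propan-2-yl)silyl]oxy}phenyl]lithium | [Li]c1cccc(O[Si](C(C)C)(C(C)C)C(C)C)c1OCOC | intermediate
25 | diethyl[2-(methoxymethoxy)-3-{[tri(propan-2-yl)silyl]oxy}phenyl]aluminium | CC[Al](CC)c1cccc(O[Si](C(C)C)(C(C)C)C(C)C)c1OCOC | intermediate
26 | [2-(methoxymethoxy)-3-(S-chain)phenoxy]tri(propan-2-yl)silane | COCOc1c(O[Si](C(C)C)(C(C)C)C(C)C)cccc1[C@](C)(C=C)CC/C=C(\C)CCC=C(C)C | intermediate
27 | 2-(methoxymethoxy)-3-(S-chain)phenol | COCOc1c(O)cccc1[C@](C)(C=C)CC/C=C(\C)CCC=C(C)C | intermediate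
28 | 2-(methoxymethoxy)-3-[2-(methoxymethoxy)-3-(S-chain)phenoxy]-5-(R-chain)cyclohex-2-en-1-one | C=C[C@@](C)(CC/C=C(\C)CCC=C(C)C)C1CC(=O)C(OCOC)=C(Oc2cccc([C@](C)(C=C)CC/C=C(\C)CCC=C(C)C)c2OCOC)C1 | intermediate
29 | lithium 6-(methoxymethoxy)-5-[2-(methoxymethoxy)-3-(S-chain)phenoxy]-3-(R-chain)cyclohexa-1,5-dien-1-olate | C=C[C@@](C)(CC/C=C(\C)CCC=C(C)C)C1C=C(O[Li])C(OCOC)=C(Oc2cccc([C@](C)(C=C)CC/C=C(\C)CCC=C(C)C)c2OCOC)C1 | intermediate
30 | 2-(methoxymethoxy)-3-[2-(methoxymethoxy)-3-(S-chain)phenoxy]-6-(phenylselanyl)-5-(R-chain)cyclohex-2-en-1-one | C=C[C@@](C)(CC/C=C(\C)CCC=C(C)C)C1CC(Oc2cccc([C@](C)(C=C)CC/C=C(\C)CCC=C(C)C)c2OCOC)=C(OCOC)C(=O)C1[Se]c1ccccc1 | intermediate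
31 | 2-(methoxymethoxy)-3-[2-(methoxymethoxy)-3-(S-chain)phenoxy]-6-(phenylseleninyl)-5-(R-chain)cyclohex-2-en-1-one | C=C[C@@](C)(CC/C=C(\C)CCC=C(C)C)C1CC(Oc2cccc([C@](C)(C=C)CC/C=C(\C)CCC=C(C)C)c2OCOC)=C(OCOC)C(=O)C1[Se](=O)c1ccccc1 | intermediate
32 | 2-(methoxymethoxy)-3-[2-(methoxymethoxy)-3-(S-chain)phenoxy]-5-(R-chain)cyclohexa-2,5-dien-1-one | C=C[C@@](C)(CC/C=C(\C)CCC=C(C)C)C1=CC(=O)C(OCOC)=C(Oc2cccc([C@](C)(C=C)CC/C=C(\C)CCC=C(C)C)c2OCOC)C1 | intermediate
33 | 2-(methoxymethoxy)-3-[2-(methoxymethoxy)-3-(S-chain)phenoxy]-5-(R-chain)phenol | C=C[C@@](C)(CC/C=C(\C)CCC=C(C)C)c1cc(O)c(OCOC)c(Oc2cccc([C@](C)(C=C)CC/C=C(\C)CCC=C(C)C)c2OCOC)c1 | intermediate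
34 | tris(trimethylsilyl) ether of 35 (all three phenolic oxygens silylated) | C=C[C@@](C)(CC/C=C(\C)CCC=C(C)C)c1cc(O[Si](C)(C)C)c(O[Si](C)(C)C)c(Oc2cccc([C@](C)(C=C)CC/C=C(\C)CCC=C(C)C)c2O[Si](C)(C)C)c1 | intermediate
35 | 3-{2-hydroxy-3-[(3S,6E)-3,7,11-trimethyldodeca-1,6,10-trien-3-yl]phenoxy}-5-[(3R,6E)-3,7,11-trimethyldodeca-1,6,10-trien-3-yl]benzene-1,2-diol | C=C[C@@](C)(CC/C=C(\C)CCC=C(C)C)c1cc(O)c(O)c(Oc2cccc([C@](C)(C=C)CC/C=C(\C)CCC=C(C)C)c2O)c1 | target

Total step count: 18.
Longest linear sequence: 12 steps (1, 2, 3, 4, 7, 8, 9, 10, 15, 16, 17, 18).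

Steps most likely to fail

Step 8. What may go wrong: conjugate addition stalls at the neopentyl-type β-carbon (retro-Michael equilibrium on the enone side), so that base-induced self-condensation of the alkoxy ketone outruns ring formation. Fallback: the two bonds would be made in separate, irreversible operations. Setting out from 14, a Mukaiyama–Michael addition of tert-butyl[(1-methoxyethenyl)oxy]dimethylsilane (LiClO4 cat., MeCN, 22–50 °C) should give the silyl enol ether methyl 5-[(tert-butyldimethylsilyl)oxy]-6-(methoxymethoxy)-3-(R-chain)hex-4-enoate F1. Buffered desilylation (Bu4NF, AcOH, THF, 0 °C) should release the keto ester methyl 6-(methoxymethoxy)-5-oxo-3-(R-chain)hexanoate F2. Dieckmann-type closure through the alkoxy enolate (KOt-Bu, THF, 0 °C) should then deliver dione 19 directly, where the route is rejoined; step 9 becomes unnecessary.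

Step 13. What may go wrong: chelation of aluminium by the ortho acetal and crowding at copper lead to linear (SN2) substitution, competing ethyl transfer or erosion of enantioselectivity. Fallback: the aryl group would be delivered from boron under alkoxide activation. Setting out from 23, lithiation as in step 13 and trapping of 24 with B(OMe)3 followed by aq. NH4Cl should give [2-(methoxymethoxy)-3-{[tri(propan-2-yl)silyl]oxy}phenyl]boronic acid F3. Condensation with 2,2-dimethylpropane-1,3-diol (MgSO4, CH2Cl2) should give 2-[2-(methoxymethoxy)-3-{[tri(propan-2-yl)silyl]oxy}phenyl]-5,5-dimethyl-1,3,2-dioxaborinane F4. Copper-catalysed enantioselective SN2′ allylic arylation of phosphate 2 with F4 (CuCl, chiral hydroxy-bearing imidazolinium chloride as NHC precursor, NaOMe, THF, 30 °C) should then return to 26.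

Step 17. What may go wrong: over-oxidation, in which peracid or the selenium by-products attack the electron-rich phenol as it forms or add to the trisubstituted alkenes, and incomplete syn-elimination from the hindered selenoxide. Fallback: ring A would be dehydrogenated by a Saegusa–Ito oxidation, which replaces steps 16 and 17. Setting out from 28, LiN(i-Pr)2 then Me3SiCl (THF, −78 °C) should give the silyl dienol ether trimethyl{[6-(methoxymethoxy)-5-[2-(methoxymethoxy)-3-(S-chain)phenoxy]-3-(R-chain)cyclohexa-1,5-dien-1-yl]oxy}silane F5. Pd(OAc)2 (MeCN, 22 °C) should convert it into dienone 32, which tautomerises to phenol 33, where the route is rejoined.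

Further compounds
F1 | step 8 | methyl 5-[(tert-butyldimethylsilyl)oxy]-6-(methoxymethoxy)-3-(R-chain)hex-4-enoate | C=C[C@@](C)(CC/C=C(\C)CCC=C(C)C)C(CC(=O)OC)C=C(COCOC)O[Si](C)(C)C(C)(C)C
F2 | step 8 | methyl 6-(methoxymethoxy)-5-oxo-3-(R-chain)hexanoate | C=C[C@@](C)(CC/C=C(\C)CCC=C(C)C)C(CC(=O)OC)CC(=O)COCOC
F3 | step 13 | [2-(methoxymethoxy)-3-{[tri(propan-2-yl)silyl]oxy}phenyl]boronic acid | OB(O)c1cccc(O[Si](C(C)C)(C(C)C)C(C)C)c1OCOC
F4 | step 13 | 2-[2-(methoxymethoxy)-3-{[tri(propan-2-yl)silyl]oxy}phenyl]-5,5-dimethyl-1,3,2-dioxaborinane | CC1(C)COB(OC1)c1cccc(O[Si](C(C)C)(C(C)C)C(C)C)c1OCOC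
F5 | step 17 | trimethyl{[6-(methoxymethoxy)-5-[2-(methoxymethoxy)-3-(S-chain)phenoxy]-3-(R-chain)cyclohexa-1,5-dien-1-yl]oxy}silane | C=C[C@@](C)(CC/C=C(\C)CCC=C(C)C)C1C=C(O[Si](C)(C)C)C(OCOC)=C(Oc2cccc([C@](C)(C=C)CC/C=C(\C)CCC=C(C)C)c2OCOC)C1
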